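## Retrosynthetic overview

1. The target is the C‑1‑hydroxylated Diels–Alder homodimer of the cis‑fused xanthanolide 8‑epi‑xanthatin; the last operations are the [4+2] dimerisation (cyclohexene ring and spiro centre) and γ‑oxygenation of the resulting β,γ‑enone.
2. 8‑epi‑Xanthatin comes from an enyne lactone by ring‑closing enyne metathesis (seven‑membered ring) with in‑flask cross‑metathesis to methyl vinyl ketone.
3. The enyne lactone comes from two fragments of equal length, a chiral alkynyl aldehyde and a γ‑allyl 2‑(methoxycarbonyl)allylboronate, joined by asymmetric allylboration–lactonisation (butyrolactone ring, C‑7/C‑8).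
4. The aldehyde is made by Evans alkylation (C‑10) and Ohira–Bestmann homologation; the boronate from methyl hex‑5‑enoate by a selenoxide route and palladium‑catalysed borylation.
5. Ring order: butyrolactone, then cycloheptadiene (metathesis), then cyclohexene with the spiro junction (Diels–Alder).

Locants C‑1 to C‑15 are xanthane locants (C‑1 ring carbon bearing the side chain, C‑5 ring CH=, C‑7/C‑8 lactone fusion, C‑10 methyl carbon, C‑11/C‑13 lactone methylene); primed locants belong to the dienophile half.

Assumption: the phosphoric acid (R)‑TRIP sends an allyl group to the Re face of an aldehyde (benzaldehyde gives the R alcohol), so its S antipode is used for the Si‑face attack needed here.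

## Route

Step 1
Reactants: 1 (4R)-4-benzyl-3-propanoyl-1,3-oxazolidin-2-one; 2 tert-butyl bromoacetate
Product: 4 tert-butyl (3S)-4-[(4R)-4-benzyl-2-oxo-1,3-oxazolidin-3-yl]-3-methyl-4-oxobutanoate, via sodium Z-enolate of the imide 3 (not isolated)
Conditions: NaN(SiMe3)2 (1.1 equiv), THF, −78 °C, 1 h; then 2 (1.5 equiv), −78 → −40 °C
Reagents that add atoms: none
Why: Evans asymmetric alkylation, in which the chelated Z‑enolate 3 is alkylated on the face away from the benzyl group, setting the methyl‑bearing centre (later C‑10) as S with dr usually above 95:5.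

Step 2
Reactants: 4 tert-butyl (3S)-4-[(4R)-4-benzyl-2-oxo-1,3-oxazolidin-3-yl]-3-methyl-4-oxobutanoate
Product: 5 tert-butyl (3S)-4-hydroxy-3-methylbutanoate
Conditions: LiBH4 (1.2 equiv), THF, 0 °C → rt
Reagents that add atoms: none
Why: Reductive cleavage of the auxiliary, in which LiBH4 attacks the activated exocyclic imide carbonyl much faster than the hindered tert‑butyl ester and the stereocentre is not touched.

Step 3
Reactants: 5 tert-butyl (3S)-4-hydroxy-3-methylbutanoate
Product: 6 tert-butyl (3S)-3-methyl-4-oxobutanoate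
Conditions: TEMPO (2,2,6,6-tetramethylpiperidin-1-oxyl, 10 mol %), PhI(OAc)2 (1.1 equiv), CH2Cl2, rt; used crude
Reagents that add atoms: none
Why: Oxoammonium (TEMPO/PhI(OAc)2) oxidation of the primary alcohol stops at the aldehyde under non‑basic conditions, so the α‑stereocentre is not epimerised if 6 is used at once.

Step 4
Reactants: 6 tert-butyl (3S)-3-methyl-4-oxobutanoate
Product: 7 tert-butyl (3S)-3-methylpent-4-ynoate
Conditions: dimethyl (1-diazo-2-oxopropyl)phosphonate (1.3 equiv), K2CO3 (2 equiv), MeOH, 0 °C → rt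
Reagents that add atoms: dimethyl (1-diazo-2-oxopropyl)phosphonate, COP(=O)(OC)C(=[N+]=[N-])C(C)=O
Why: Ohira–Bestmann variant of the Seyferth–Gilbert homologation, in which the diazomethylphosphonate anion made in the flask converts the aldehyde into the terminal alkyne under K2CO3/MeOH at 0 °C, mild enough to keep the α‑centre and the tert‑butyl ester intact.

Step 5
Reactants: 7 tert-butyl (3S)-3-methylpent-4-ynoate
Product: 8 (3S)-3-methylpent-4-ynal
Conditions: iBu2AlH (1.05 equiv), PhMe, −78 °C; MeOH, aq. Rochelle salt; water washes; kept as a dried, titrated PhMe solution (volatile)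
Reagents that add atoms: none
Why: Partial reduction of an ester, in which the aluminium hemiacetal from the tert‑butyl ester survives at −78 °C until hydrolysis, so the aldehyde appears only on work‑up and the centre (now β to the carbonyl) cannot epimerise.

Step 6
Reactants: 9 methyl hex-5-enoate
Product: 11 methyl 2-(phenylselanyl)hex-5-enoate (racemic), via lithium enolate of the ester 10 (not isolated)
Conditions: LiN(iPr)2 (1.1 equiv), THF, −78 °C; PhSeBr (1.05 equiv), −78 °C
Reagents that add atoms: phenylselenenyl bromide, Br[Se]c1ccccc1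
Why: α‑Selenenylation of an ester enolate, in which PhSeBr is consumed by enolate 10 at −78 °C faster than it can add to the terminal alkene; the new centre is racemic and is erased in step 8.

Step 7
Reactants: 11 methyl 2-(phenylselanyl)hex-5-enoate
Product: 13 methyl 2-(hydroxymethyl)-2-(phenylselanyl)hex-5-enoate (racemic), via lithium enolate of the selenide 12 (not isolated)
Conditions: LiN(iPr)2 (1.15 equiv), THF, −78 °C; CH2O (gas from cracked paraformaldehyde), −78 → −40 °C; AcOH (1.2 equiv), −78 °C
Reagents that add atoms: formaldehyde, C=O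
Why: Aldol addition of the selenium‑stabilised enolate 12 to monomeric formaldehyde installs the one‑carbon arm that later becomes the exocyclic methylene; the quaternary centre is racemic and is erased in step 8.

Step 8
Reactants: 13 methyl 2-(hydroxymethyl)-2-(phenylselanyl)hex-5-enoate
Product: 15 methyl (2E)-2-(hydroxymethyl)hexa-2,5-dienoate, via selenoxide 14 (not isolated)
Conditions: H2O2 (30 % aq., 2.5 equiv), pyridine (2 equiv), CH2Cl2, 0 °C → rt
Reagents that add atoms: none
Why: Selenoxide syn‑elimination, in which selenoxide 14 eliminates away from the hydroxylated carbon (allylic alcohol, not enol) to give the conjugated acrylate, mainly the E isomer with the allyl group trans to the ester.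

Step 9
Reactants: 15 methyl (2E)-2-(hydroxymethyl)hexa-2,5-dienoate
Product: 16 methyl (2E)-2-(acetoxymethyl)hexa-2,5-dienoate
Conditions: Ac2O (1.5 equiv), pyridine, 4-(dimethylamino)pyridine (5 mol %), CH2Cl2, 0 °C
Reagents that add atoms: acetic anhydride, CC(=O)OC(C)=O
Why: Nucleophile‑catalysed O‑acetylation turns the hydroxyl into the leaving group needed for π‑allyl formation without touching the skipped diene.

Step 10
Reactants: 16 methyl (2E)-2-(acetoxymethyl)hexa-2,5-dienoate
Product: 17 methyl (2E)-2-[(4,4,5,5-tetramethyl-1,3,2-dioxaborolan-2-yl)methyl]hexa-2,5-dienoate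
Conditions: B2pin2 (1.1 equiv), Pd2(dba)3 (2.5 mol %, zerovalent palladium), DMSO, 50 °C
Reagents that add atoms: bis(pinacolato)diboron, CC1(C)OB(OC1(C)C)B1OC(C)(C)C(C)(C)O1
Why: Miyaura‑type allylic borylation, in which zerovalent palladium ionises the acetate to a π‑allyl complex and boron is delivered to the unsubstituted terminus, keeping the conjugated acrylate with the allyl group cis to CH2B, while syn/anti equilibration of the π‑allyl funnels any Z acetate to the same boronate.

Step 11
Reactants: 8 (3S)-3-methylpent-4-ynal; 17 methyl (2E)-2-[(4,4,5,5-tetramethyl-1,3,2-dioxaborolan-2-yl)methyl]hexa-2,5-dienoate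
Product: 19 (4R,5R)-3-methylidene-5-[(2S)-2-methylbut-3-yn-1-yl]-4-(prop-2-en-1-yl)oxolan-2-one, via syn borate adduct 18 (not isolated)
Conditions: 17 (1.2 equiv), (S)-TRIP [(S)-3,3'-bis(2,4,6-triisopropylphenyl)-1,1'-binaphthyl-2,2'-diyl hydrogen phosphate, 10 mol %], 4 Å MS, PhMe, −30 °C → rt; then TsOH·H2O (10 mol %), rt
Reagents that add atoms: none
Why: Chiral‑phosphoric‑acid‑catalysed allylboration with tandem lactonisation, in which the closed chair (Zimmerman–Traxler) transition state with the γ‑allyl group axial gives the syn adduct 18 (cis C‑7/C‑8), the S acid directs attack to the Si face of the aldehyde (C‑8 R, C‑7 R) independently of the remote methyl centre, and the borate closes onto the ester with loss of MeOBpin.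

Step 12
Reactants: 19 (4R,5R)-3-methylidene-5-[(2S)-2-methylbut-3-yn-1-yl]-4-(prop-2-en-1-yl)oxolan-2-one; 20 but-3-en-2-one (methyl vinyl ketone)
Product: 22 8-epi-xanthatin, (3aR,7S,8aR)-7-methyl-3-methylidene-6-[(1E)-3-oxobut-1-en-1-yl]-3,3a,4,7,8,8a-hexahydro-2H-cyclohepta[b]furan-2-one, via 6-vinyl triene 21 (not isolated)
Conditions: 20 (10 equiv), second-generation Hoveyda–Grubbs catalyst RuCl2(H2IMes)(=CH-C6H4-2-OiPr) (10 mol %), CH2Cl2 (5 mM), 40 °C
Reagents that add atoms: none
Why: Domino ring‑closing enyne metathesis/cross‑metathesis, in which the ruthenium carbene formed at the allyl terminus closes the seven‑membered ring onto the alkyne (exo mode) to give the 1‑vinylcycloheptene 21, whose vinyl group then undergoes E‑selective cross‑metathesis with excess 20, while the electron‑poor lactone methylene is inert and no stereocentre is touched.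

Step 13
Reactants: 22 8-epi-xanthatin (two molecules)
Product: 23 Diels–Alder dimer (1(2)-ene with H at C‑3; new bonds C3–C11' and C5–C13')
Conditions: neat (or 3 M in PhMe), BHT (5 mol %), Ar, dark, 80 °C, 36–48 h
Reagents that add atoms: none
Why: Thermal Diels–Alder homodimerisation, in which the s‑cis dienone C5=C1–C2=C3 of one molecule adds to the exocyclic C11'=C13' alkene of a second in the "ortho" sense (C3–C11', C5–C13'), endo to the lactone carbonyl, on the convex (H‑7'/H‑8') face of the cis‑fused lactone and with the new C5–C13' bond cis to the C‑10 methyl, which sets the spiro centre C‑11', C‑5 and the later erased C‑3 as in the natural dimer series.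

Step 14
Reactants: 23 Diels–Alder dimer
Product: 25 CNP0168949.1 (target), via C‑1 hydroperoxide 24 (not isolated)
Conditions: O2 (1 atm), DBU (1,8-diazabicyclo[5.4.0]undec-7-ene, 0.3 equiv), P(OEt)3 (1.5 equiv), MeCN, −20 → 0 °C
Reagents that add atoms: dioxygen, O=O
Why: Base‑mediated dienolate autoxidation (γ‑hydroxylation), in which DBU reversibly removes H‑3 (α to the acetyl group and allylic, the most acidic proton), the dienolate takes up O2 at C‑1 with shift of the alkene into conjugation, attack coming anti to the pseudo‑axial H‑5 (chair‑like, trans ring fusion, OH cis to the C‑10 methyl), and P(OEt)3 reduces hydroperoxide 24 as it forms.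

## Compound list

1 | (4R)-4-benzyl-3-propanoyl-1,3-oxazolidin-2-one | CCC(=O)N1[C@H](Cc2ccccc2)COC1=O | starting material
2 | tert-butyl bromoacetate | CC(C)(C)OC(=O)CBr | starting material
3 | sodium Z-enolate of 1 (not isolated) | C/C=C(\[O-])N1[C@H](Cc2ccccc2)COC1=O.[Na+] | intermediate
4 | tert-butyl (3S)-4-[(4R)-4-benzyl-2-oxo-1,3-oxazolidin-3-yl]-3-methyl-4-oxobutanoate | CC(C)(C)OC(=O)C[C@H](C)C(=O)N1[C@H](Cc2ccccc2)COC1=O | intermediate
5 | tert-butyl (3S)-4-hydroxy-3-methylbutanoate | CC(C)(C)OC(=O)C[C@H](C)CO | intermediate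
6 | tert-butyl (3S)-3-methyl-4-oxobutanoate | CC(C)(C)OC(=O)C[C@H](C)C=O | intermediate
7 | tert-butyl (3S)-3-methylpent-4-ynoate | CC(C)(C)OC(=O)C[C@H](C)C#C | intermediate
8 | (3S)-3-methylpent-4-ynal | O=CC[C@H](C)C#C | intermediate
9 | methyl hex-5-enoate | C=CCCCC(=O)OC | starting material
10 | lithium enolate of 9 (not isolated) | C=CCCC=C([O-])OC.[Li+] | intermediate
11 | methyl 2-(phenylselanyl)hex-5-enoate (racemic) | C=CCCC([Se]c1ccccc1)C(=O)OC | intermediate
12 | lithium enolate of 11 (not isolated) | C=CCCC([Se]c1ccccc1)=C([O-])OC.[Li+] | intermediate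
13 | methyl 2-(hydroxymethyl)-2-(phenylselanyl)hex-5-enoate (racemic) | C=CCCC(CO)([Se]c1ccccc1)C(=O)OC | intermediate
14 | selenoxide of 13 (not isolated) | C=CCCC(CO)([Se](=O)c1ccccc1)C(=O)OC | intermediate
15 | methyl (2E)-2-(hydroxymethyl)hexa-2,5-dienoate | C=CC/C=C(\CO)C(=O)OC | intermediate
16 | methyl (2E)-2-(acetoxymethyl)hexa-2,5-dienoate | C=CC/C=C(\COC(C)=O)C(=O)OC | intermediate
17 | methyl (2E)-2-[(4,4,5,5-tetramethyl-1,3,2-dioxaborolan-2-yl)methyl]hexa-2,5-dienoate | C=CC/C=C(\CB1OC(C)(C)C(C)(C)O1)C(=O)OC | intermediate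
18 | methyl (3R,4R,6S)-6-methyl-2-methylidene-4-[(4,4,5,5-tetramethyl-1,3,2-dioxaborolan-2-yl)oxy]-3-(prop-2-en-1-yl)oct-7-ynoate (not isolated) | C=C(C(=O)OC)[C@@H](CC=C)[C@H](OB1OC(C)(C)C(C)(C)O1)C[C@H](C)C#C | intermediate
19 | (4R,5R)-3-methylidene-5-[(2S)-2-methylbut-3-yn-1-yl]-4-(prop-2-en-1-yl)oxolan-2-one | C=C1C(=O)O[C@H](C[C@H](C)C#C)[C@@H]1CC=C | intermediate
20 | but-3-en-2-one (methyl vinyl ketone) | C=CC(C)=O | starting material
21 | (3aR,7S,8aR)-6-ethenyl-7-methyl-3-methylidene-3,3a,4,7,8,8a-hexahydro-2H-cyclohepta[b]furan-2-one (not isolated) | C=C1C(=O)O[C@@H]2C[C@H](C)C(C=C)=CC[C@H]12 | intermediate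
22 | 8-epi-xanthatin, (3aR,7S,8aR)-7-methyl-3-methylidene-6-[(1E)-3-oxobut-1-en-1-yl]-3,3a,4,7,8,8a-hexahydro-2H-cyclohepta[b]furan-2-one | C=C1C(=O)O[C@@H]2C[C@H](C)C(/C=C/C(C)=O)=CC[C@H]12 | intermediate
23 | Diels–Alder dimer of 22 (1(2)-ene, H at C‑3 cis to H‑5; bonds C3–C11' and C5–C13'; spiro C‑11') | C=C1C(=O)O[C@@H]2C[C@H](C)C3=C[C@H](C(C)=O)[C@@]4(C[C@@H]3C[C@H]12)C(=O)O[C@@H]1C[C@H](C)C(/C=C/C(C)=O)=CC[C@@H]14 | intermediate
24 | C‑1 hydroperoxide of the target (1-OOH, 2(3)-ene; not isolated) | C=C1C(=O)O[C@@H]2C[C@H](C)[C@@]3(OO)C=C(C(C)=O)[C@@]4(C[C@@H]3C[C@H]12)C(=O)O[C@@H]1C[C@H](C)C(/C=C/C(C)=O)=CC[C@@H]14 | intermediate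
25 | CNP0168949.1 (1-hydroxy-2(3)-ene dimer) | C=C1C(=O)O[C@@H]2C[C@H](C)[C@@]3(O)C=C(C(C)=O)[C@@]4(C[C@@H]3C[C@H]12)C(=O)O[C@@H]1C[C@H](C)C(/C=C/C(C)=O)=CC[C@@H]14 | target

## Step count and risks

Total step count: 14.
Longest linear sequence: 9 steps (steps 1–5 then 11–14; equally steps 6–10 then 11–14).

Most likely to fail:

**Step 13 (Diels–Alder dimerisation).** Regio‑, endo‑ and facial selectivity are not enforced by anything but the substrate, and the product still carries a lactone methylene and a dienone, so oligomers can form. The fallback sets out from 22 and assigns the two roles. Dimethylamine (2 M in THF, 0 °C) adds to the lactone methylene of 22 to give the Michael adduct 13-(dimethylamino)-11,13-dihydro-8-epi-xanthatin F5 (drawn as one C‑11 epimer; the centre is erased on unmasking), which can act only as the diene. Heating F5 (3 equiv) with 22 (1 equiv) at 70 °C gives the cross‑adduct, the 13-dimethylamino-11,13-dihydro derivative of the dimer F6, which cannot react further as a dienophile. Quaternisation with MeI gives the trimethylammonium iodide F7, and aqueous NaHCO3 eliminates trimethylamine to restore the methylene, coming back to the route at 23.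

**Step 14 (γ‑oxygenation).** DBU may instead deprotonate the dienone of the other half, isomerise the lactone methylene, or give the C‑1 epimer. A singlet‑oxygen ene reaction is not an alternative, because it would deliver oxygen syn to H‑3 and H‑5 and give the C‑1 epimer. The fallback sets out from 23: Ac2O/Et3N/4-(dimethylamino)pyridine converts the more acidic β,γ‑unsaturated ketone into the conjugated dienol acetate F8 (enol acetate geometry not controlled). mCPBA (NaHCO3, CH2Cl2, −20 °C) then epoxidises its electron‑rich C1=C2 bond from the axial direction anti to H‑5, and the epoxy acetate collapses with loss of the acetyl group to the 1‑hydroxy‑2(3)‑enone, coming back at 25.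

**Step 11 (asymmetric allylboration–lactonisation).** The ester‑bearing boronate is a sluggish partner and the catalyst must override a remote stereocentre. The fallback sets out from 15 and 8 and trades catalyst control for a metal‑mediated Barbier reaction. PBr3 (Et2O, 0 °C) converts 15 into methyl (2Z)-2-(bromomethyl)hexa-2,5-dienoate F1. Indium powder with 8 in THF–H2O gives, through a cyclic transition state, the syn hydroxy esters methyl (3R,4R,6S)-4-hydroxy-6-methyl-2-methylidene-3-(prop-2-en-1-yl)oct-7-ynoate F2 and its (3S,4S,6S) isomer F3 in roughly equal amounts. Acid (TsOH) lactonises both; the unwanted (4S,5S)-3-methylidene-5-[(2S)-2-methylbut-3-yn-1-yl]-4-(prop-2-en-1-yl)oxolan-2-one F4 is a diastereomer of the wanted lactone and is removed by chromatography, coming back to the route at 19 (at most half the material).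

## Further compounds

F1 | step 11 | methyl (2Z)-2-(bromomethyl)hexa-2,5-dienoate | C=CC/C=C(\CBr)C(=O)OC
F2 | step 11 | methyl (3R,4R,6S)-4-hydroxy-6-methyl-2-methylidene-3-(prop-2-en-1-yl)oct-7-ynoate | C=C(C(=O)OC)[C@@H](CC=C)[C@H](O)C[C@H](C)C#C
F3 | step 11 | methyl (3S,4S,6S)-4-hydroxy-6-methyl-2-methylidene-3-(prop-2-en-1-yl)oct-7-ynoate | C=C(C(=O)OC)[C@H](CC=C)[C@@H](O)C[C@H](C)C#C
F4 | step 11 | (4S,5S)-3-methylidene-5-[(2S)-2-methylbut-3-yn-1-yl]-4-(prop-2-en-1-yl)oxolan-2-one | C=C1C(=O)O[C@@H](C[C@H](C)C#C)[C@H]1CC=C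
F5 | step 13 | 13-(dimethylamino)-11,13-dihydro-8-epi-xanthatin | CN(C)C[C@@H]1C(=O)O[C@@H]2C[C@H](C)C(/C=C/C(C)=O)=CC[C@H]12
F6 | step 13 | 13-dimethylamino-11,13-dihydro derivative of dimer 23 | CN(C)C[C@@H]1C(=O)O[C@@H]2C[C@H](C)C3=C[C@H](C(C)=O)[C@@]4(C[C@@H]3C[C@H]12)C(=O)O[C@@H]1C[C@H](C)C(/C=C/C(C)=O)=CC[C@@H]14
F7 | step 13 | trimethylammonium iodide of F6 | C[N+](C)(C)C[C@@H]1C(=O)O[C@@H]2C[C@H](C)C3=C[C@H](C(C)=O)[C@@]4(C[C@@H]3C[C@H]12)C(=O)O[C@@H]1C[C@H](C)C(/C=C/C(C)=O)=CC[C@@H]14.[I-]
F8 | step 14 | dienol acetate of dimer 23 (1(2),3(4)-diene, 4-acetoxy) | C=C1C(=O)O[C@@H]2C[C@H](C)C3=CC(=C(C)OC(C)=O)[C@@]4(C[C@@H]3C[C@H]12)C(=O)O[C@@H]1C[C@H](C)C(/C=C/C(C)=O)=CC[C@@H]14
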